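**Plan**
- The side chain is numbered C1' (OCH2) to C8' (=CH2). The enabling feature is the (E)-C2'=C3' olefin with CH3 on C3' and the aryloxymethyl carbon C1' on C2', bound through oxygen to the benzene ring. This is the pattern left when CH3 and a metal add syn across a terminal alkyne and the alkenyl–metal bond is then C-alkylated.
- Retrosynthesis: the C6' hydroxyl is masked as a TBS ether and the cinnamyl alcohol is taken back to the methyl ester. C3'–CH3 and C1'–C2' are then cut in one operation, giving a silyl-protected (R)-enyne, AlMe3 and an aryl chloromethyl ether. The enyne is cut at C6'–C7' (4-pentynal + isopropenylmagnesium bromide) and the chloromethyl ether at O–C1' (methyl sinapate + MeSCH2Cl).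
- Forward: no ring is formed. The enyne arm (steps 1–4) and the aryl arm (steps 5–6) are made separately and joined with AlMe3 in step 7; ester reduction and desilylation follow (steps 8–9).
- Stereochemistry: C6' (R) comes from a Sharpless kinetic resolution of the racemic allylic alcohol. The E geometry of C2'=C3' comes from syn carbometalation and retentive trapping. The cinnamyl E olefin is bought with methyl sinapate.

Key step: step 7

Assumption: methyl sinapate is taken as a purchasable ester (otherwise one Fischer esterification of sinapic acid), and its E olefin is carried unchanged into the target.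

**Step 1**
Reactants: 1 4-pentyn-1-ol
Product: 2 4-pentynal
Conditions: Dess–Martin periodinane, CH2Cl2, 0 °C to rt; aq. NaHCO3 wash; solution concentrated cold and used directly
Reagents that add atoms: none
Why: Dess–Martin oxidation stops at the aldehyde and does not touch the terminal alkyne, and keeping the volatile, self-condensing aldehyde in solution avoids losses.

**Step 2**
Reactants: 2 4-pentynal; 3 isopropenylmagnesium bromide
Product: 4 (±)-2-methylhept-1-en-6-yn-3-ol
Conditions: THF, −78 to 0 °C; then H2O
Reagents that add atoms: none
Why: Grignard 1,2-addition of the alkenylmagnesium reagent to the aldehyde at −78 °C should be much faster than deprotonation of the alkyne C–H or the α-CH2, and forms the C6'–C7' bond and the carbinol centre as a racemate that step 3 resolves.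

**Step 3**
Reactants: 4 (±)-2-methylhept-1-en-6-yn-3-ol
Product: 5 (R)-2-methylhept-1-en-6-yn-3-ol
Conditions: Ti(OiPr)4 (cat.), L-(+)-diisopropyl tartrate, t-BuOOH (0.6 equiv), 4 Å molecular sieves, CH2Cl2, −20 °C; stopped a little beyond half conversion; chromatography
Reagents that add atoms: none
Why: Sharpless kinetic resolution: the titanium tartrate complex built from L-(+)-diisopropyl tartrate epoxidises the (S)-enantiomer of a secondary allylic alcohol of this substitution pattern (OH > alkenyl > alkyl) far faster than the (R)-enantiomer, so the recovered alcohol should be (R)-5, which carries the C6' configuration of the target.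

**Step 4**
Reactants: 5 (R)-2-methylhept-1-en-6-yn-3-ol
Product: 6 (R)-3-(tert-butyldimethylsilyloxy)-2-methylhept-1-en-6-yne
Conditions: TBSCl, imidazole, DMF, rt
Reagents that add atoms: tert-butyldimethylsilyl chloride, CC(C)(C)[Si](C)(C)Cl
Why: Silylation with TBSCl and imidazole in DMF is routine for secondary allylic alcohols and removes the O–H that would otherwise consume AlMe3 in step 7, without touching the stereocentre.

**Step 5**
Reactants: 7 methyl sinapate; 8 chloromethyl methyl sulfide
Product: 9 methyl (E)-3-[3,5-dimethoxy-4-(methylsulfanylmethoxy)phenyl]acrylate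
Conditions: NaH, DMF, 0 °C; then 8, 0 °C to rt
Reagents that add atoms: none
Why: Williamson etherification of the sodium phenoxide with the α-chloro sulfide gives the methylthiomethyl ether (an O,S-acetal); the phenoxide flanked by two methoxy groups still alkylates readily in DMF and the enoate is not attacked by the soft phenoxide.

**Step 6**
Reactants: 9 methyl (E)-3-[3,5-dimethoxy-4-(methylsulfanylmethoxy)phenyl]acrylate
Product: 10 methyl (E)-3-[4-(chloromethoxy)-3,5-dimethoxyphenyl]acrylate
Conditions: SO2Cl2 (1.05 equiv), cyclohexene, CH2Cl2, −78 to 0 °C; volatiles removed in vacuo, residue triturated with dry pentane and used at once under argon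
Reagents that add atoms: sulfuryl chloride, O=S(=O)(Cl)Cl
Why: Chlorinolysis of a methylthiomethyl ether: SO2Cl2 chlorinates sulfur much faster than it attacks the acceptor-substituted olefin or the arene, the chlorosulfonium ion collapses to the aryl chloromethyl ether and MeSCl, and cyclohexene takes up the MeSCl before it can add to the cinnamate.

**Step 7**
Reactants: 6 (R)-3-(tert-butyldimethylsilyloxy)-2-methylhept-1-en-6-yne; 10 methyl (E)-3-[4-(chloromethoxy)-3,5-dimethoxyphenyl]acrylate; 11 trimethylaluminium
Product: 13 methyl (E)-3-[4-[(2E,6R)-6-(tert-butyldimethylsilyloxy)-3,7-dimethylocta-2,7-dienoxy]-3,5-dimethoxyphenyl]acrylate, via (E)-alkenyldimethylalane 12 (not isolated)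
Conditions: 6, 11 (2 equiv), Cp2ZrCl2 (25 mol %), CH2Cl2, 0 °C to rt; excess 11 and solvent removed in vacuo; CH2Cl2, then 10, −40 to 0 °C; cold aq. potassium sodium tartrate quench
Reagents that add atoms: none
Why: Cp2ZrCl2 and AlMe3 exchange methyl for chloride to give a chloride-bridged methylzirconocene–aluminium pair (tetravalent zirconium throughout) that adds CH3 and metal syn across the terminal alkyne of 6, CH3 to the internal carbon, forming the C3'–CH3 bond and, after transfer of the alkenyl group to aluminium, the (E)-alkenylalane 12. With the excess AlMe3 pumped off, the Lewis-acidic aluminium of 12 pulls the chloride from 10 and the resulting aryloxymethyl oxocarbenium ion pair is captured by the alkenyl–aluminium bond with retention at the sp2 carbon, forming the C1'–C2' bond. The closest known reaction type is the zirconium-catalysed methylalumination of terminal alkynes with trapping of the alkenylalane by chloromethyl methyl ether or ethyl chloroformate; 10 differs only in carrying an aryl group on oxygen, and its two ortho methoxy groups turn that oxygen out of conjugation with the ring, so it should assist ionisation much as an alkoxy oxygen does. No ring is closed and no stereocentre is created; the silyl ether at C6' is remote from both reacting carbons and is carried through unchanged. The selectivities needed are methyl at the internal alkyne carbon with syn addition and retentive trapping (inherent in the mechanism and together fixing the E geometry), reaction at the alkyne only (the 1,1-disubstituted olefin of 6 is inert to this reagent pair at ambient temperature and the hydroxyl is masked) and transfer of the alkenyl instead of a methyl group from aluminium (the sp2 carbon–aluminium bond is the more nucleophilic one). The methyl cinnamate of 10 should survive because alkenylalanes do not add to enoates without a further catalyst, which is why the enoates made by the chloroformate trapping persist in the same medium.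

**Step 8**
Reactants: 13 methyl (E)-3-[4-[(2E,6R)-6-(tert-butyldimethylsilyloxy)-3,7-dimethylocta-2,7-dienoxy]-3,5-dimethoxyphenyl]acrylate
Product: 14 (E)-3-[4-[(2E,6R)-6-(tert-butyldimethylsilyloxy)-3,7-dimethylocta-2,7-dienoxy]-3,5-dimethoxyphenyl]prop-2-en-1-ol
Conditions: iBu2AlH (2.5 equiv), CH2Cl2, −78 °C; then aq. potassium sodium tartrate
Reagents that add atoms: none
Why: 1,2-Reduction of an α,β-unsaturated ester with iBu2AlH at −78 °C is the standard route from cinnamates to cinnamyl alcohols and leaves the silyl ether, the allyl aryl ether and the unactivated olefins alone.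

**Step 9**
Reactants: 14 (E)-3-[4-[(2E,6R)-6-(tert-butyldimethylsilyloxy)-3,7-dimethylocta-2,7-dienoxy]-3,5-dimethoxyphenyl]prop-2-en-1-ol
Product: 15 (E)-3-[4-[(2E,6R)-6-hydroxy-3,7-dimethylocta-2,7-dienoxy]-3,5-dimethoxyphenyl]prop-2-en-1-ol (CNP0161487.1)
Conditions: Bu4NF, THF, 0 °C to rt; then H2O
Reagents that add atoms: none
Why: Fluoride-induced desilylation with Bu4NF cleaves only the Si–O bond under mildly basic conditions, so the C6' configuration, the acid-sensitive electron-rich cinnamyl alcohol and the allyl aryl ether should all be preserved.

**Compound list**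
1 | 4-pentyn-1-ol | C#CCCCO | starting material
2 | 4-pentynal | C#CCCC=O | intermediate
3 | isopropenylmagnesium bromide | C=C(C)[Mg]Br | starting material
4 | (±)-2-methylhept-1-en-6-yn-3-ol | C=C(C)C(O)CCC#C | intermediate
5 | (R)-2-methylhept-1-en-6-yn-3-ol | C=C(C)[C@H](O)CCC#C | intermediate
6 | (R)-3-(tert-butyldimethylsilyloxy)-2-methylhept-1-en-6-yne | C=C(C)[C@H](O[Si](C)(C)C(C)(C)C)CCC#C | intermediate
7 | methyl sinapate, methyl (E)-3-(4-hydroxy-3,5-dimethoxyphenyl)acrylate | COC(=O)/C=C/c1cc(OC)c(O)c(OC)c1 | starting material
8 | chloromethyl methyl sulfide | CSCCl | starting material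
9 | methyl (E)-3-[3,5-dimethoxy-4-(methylsulfanylmethoxy)phenyl]acrylate | CSCOc1c(OC)cc(/C=C/C(=O)OC)cc1OC | intermediate
10 | methyl (E)-3-[4-(chloromethoxy)-3,5-dimethoxyphenyl]acrylate | ClCOc1c(OC)cc(/C=C/C(=O)OC)cc1OC | intermediate
11 | trimethylaluminium | C[Al](C)C | starting material
12 | [(1E,5R)-5-(tert-butyldimethylsilyloxy)-2,6-dimethylhepta-1,6-dien-1-yl]dimethylalane | C=C(C)[C@H](O[Si](C)(C)C(C)(C)C)CC/C(C)=C/[Al](C)C | intermediate (not isolated)
13 | methyl (E)-3-[4-[(2E,6R)-6-(tert-butyldimethylsilyloxy)-3,7-dimethylocta-2,7-dienoxy]-3,5-dimethoxyphenyl]acrylate | C=C(C)[C@H](O[Si](C)(C)C(C)(C)C)CC/C(C)=C/COc1c(OC)cc(/C=C/C(=O)OC)cc1OC | intermediate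
14 | (E)-3-[4-[(2E,6R)-6-(tert-butyldimethylsilyloxy)-3,7-dimethylocta-2,7-dienoxy]-3,5-dimethoxyphenyl]prop-2-en-1-ol | C=C(C)[C@H](O[Si](C)(C)C(C)(C)C)CC/C(C)=C/COc1c(OC)cc(/C=C/CO)cc1OC | intermediate
15 | (E)-3-[4-[(2E,6R)-6-hydroxy-3,7-dimethylocta-2,7-dienoxy]-3,5-dimethoxyphenyl]prop-2-en-1-ol | C=C(C)[C@H](O)CC/C(C)=C/COc1c(OC)cc(/C=C/CO)cc1OC | target

**Step count**
Total steps: 9. Longest linear sequence: 7 steps (1 → 2 → 4 → 5 → 6 → 13 → 14 → 15; steps 1–4, 7, 8, 9).

**Steps most likely to fail**

Step 7. Alkenyl transfer to the aryloxymethyl cation may be too slow, so that methyl transfer, self-condensation of the cation or attack at the ester competes. The Me2AlCl set free may also re-ionise the prenyl-type aryl ether once it has formed. The fallback sets out from 6 and returns at 13. Alane 12 is generated as in step 7 and quenched with ethyl chloroformate to give ethyl (2E,6R)-6-(tert-butyldimethylsilyloxy)-3,7-dimethylocta-2,7-dienoate F1. Reduction with iBu2AlH (CH2Cl2, −78 °C) gives (2E,6R)-6-(tert-butyldimethylsilyloxy)-3,7-dimethylocta-2,7-dien-1-ol F2. Mitsunobu etherification of F2 with methyl sinapate 7 (PPh3, diisopropyl azodicarboxylate, THF, 0 °C) then forms the C1'–O bond instead of C1'–C2' and delivers 13.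

Step 6. Chlorination may spill over to the ring or the olefin, and the α-chloro ether may hydrolyse or oligomerise during isolation, so that no clean electrophile reaches step 7. The fallback reverses the polarity of the same C1'–C2' bond; it sets out from 7 and 6 and returns at 13. Phenol 7 is O-alkylated with tributyl(iodomethyl)stannane (K2CO3, DMF) to methyl (E)-3-[3,5-dimethoxy-4-(tributylstannylmethoxy)phenyl]acrylate F3. Alane 12, made from 6 and 11 as in step 7, is quenched with I2 to tert-butyl[[(3R,6E)-7-iodo-2,6-dimethylhepta-1,6-dien-3-yl]oxy]dimethylsilane F4. Stille coupling of F3 with F4 (Pd(PPh3)4, CuI, CsF, DMF) should then give 13.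

Step 3. The rate difference between the enantiomers may be too small, or the volatile alcohol may be lost on separation from the epoxy alcohol, leaving material of low enantiomeric purity; half of the material is consumed in any case. The fallback replaces resolution by asymmetric reduction; it sets out from 4 and returns at 5. Racemic 4 is oxidised with Dess–Martin periodinane (CH2Cl2) to 2-methylhept-1-en-6-yn-3-one F5. F5 is reduced with catecholborane and catalytic (S)-1-methyl-3,3-diphenyl-tetrahydro-1H,3H-pyrrolo[1,2-c][1,3,2]oxazaborole (Corey–Bakshi–Shibata reduction, toluene, −78 °C). The α-branched alkenyl group should act as the larger substituent, so (R)-5 is expected, and catecholborane at this temperature should not hydroborate the alkyne.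

**Further compounds**
F1 | step 7 | ethyl (2E,6R)-6-(tert-butyldimethylsilyloxy)-3,7-dimethylocta-2,7-dienoate | C=C(C)[C@H](O[Si](C)(C)C(C)(C)C)CC/C(C)=C/C(=O)OCC
F2 | step 7 | (2E,6R)-6-(tert-butyldimethylsilyloxy)-3,7-dimethylocta-2,7-dien-1-ol | C=C(C)[C@H](O[Si](C)(C)C(C)(C)C)CC/C(C)=C/CO
F3 | step 6 | methyl (E)-3-[3,5-dimethoxy-4-(tributylstannylmethoxy)phenyl]acrylate | CCCC[Sn](CCCC)(CCCC)COc1c(OC)cc(/C=C/C(=O)OC)cc1OC
F4 | step 6 | tert-butyl[[(3R,6E)-7-iodo-2,6-dimethylhepta-1,6-dien-3-yl]oxy]dimethylsilane | C=C(C)[C@H](O[Si](C)(C)C(C)(C)C)CC/C(C)=C/I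
F5 | step 3 | 2-methylhept-1-en-6-yn-3-one | C=C(C)C(=O)CCC#C
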